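Two lengths and the choice between them were asked, and the readings I had did not show the number of chains.

| setting | gamma | epsilon | ochre | violet |
|---|---|---|---|---|
| free monomer | 1 M | 1 M | 1.0 M | 1.0 M |
| transfer agent | 0.10 M | 0.10 M | 0.100 M | 0.100 M |
| initiator | 0.13 mol% | 0.2 mol% | 0.26 mol% | 0.26 mol% |
| remark | run made earlier | run made earlier |  |  |
| time |  |  | 8.0 h | 2.5 h |

| run | time / h | monomer in chains / % | free monomer / % |
|---|---|---|---|
| gamma | 2.00 | 3.4 | 96.0 |
| gamma | 4.00 | 7.5 | 92.6 |
| gamma | 6.00 | 9.1 | 91.2 |
| gamma | 8.00 | 9.9 | 88.7 |
| gamma | 10.0 | 11.0 | 89.2 |
| epsilon | 2.00 | 5.9 | 93.3 |
| epsilon | 4.00 | 11.2 | 88.7 |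
| epsilon | 6.00 | 13.6 | 87.3 |
| epsilon | 8.00 | 15.3 | 85.1 |
| epsilon | 10.0 | 15.3 | 83.3 |

(each reading ± 0.5 percentage points)

- percent here means free monomer units held: one self-condensation product counts as two
- the average divides the monomer in chains by the number of chains begun, living and dead together
- what was read earlier has a scatter of 0.5 percentage points, one standard deviation
- steps thought possible: 2 free monomer -> self-condensation product; free monomer + living end -> monomer in chains + living end; free monomer + initiator -> spent initiator; free monomer + initiator -> living end + monomer in chains; living end + transfer agent -> dead chain
- the earlier runs do not show the number of chains; that part of a forecast is a guess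

* which of the two ends with the longer chains by the average number of monomer units in a chain (chains begun, living or dead) ("neither" if they lie within 10 %) (ochre / violet / neither)
* average number of monomer units in a chain (chains begun, living or dead) at the end, ochre
* average number of monomer units in a chain (chains begun, living or dead) at the end, violet

In the steps thought possible, one initiator is used for each chain begun. So monomer in chains divided by initiator charged, as fractions of the free monomer charged, is a floor under the average length (the number-average degree of polymerisation). I reached that floor for ochre from two separate runs. At 8.00 h, gamma gave 76.2 units per initiator charged and epsilon gave 76.5. On logarithms, the rise in monomer in chains from gamma to epsilon over the rise in loading was 1.01, so the loading cancelled between these runs. I assumed this held at the higher loading of ochre and reckoned 76.3 for it.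

At 2.00 h the two runs parted, with gamma at 26.2 and epsilon at 29.5. The scatter of a reading, divided by the charge, came to 3.85 units in gamma, more than the 2.50 in epsilon, and the gap of 3.35 lay within gamma's scatter. So I trusted epsilon. Its monomer in chains had grown to about twice its first reading by 4.00 h, so I scaled that first reading in proportion to time. For violet this gave 36.9 units per initiator charged at 2.5 h. My reckoning therefore put ochre longer than violet.

The forecast also chose ochre, with 105 for ochre (from 72 to 170) and 60 for violet (from 37 to 105). Its divisor was a guess below the charge: “Efficiency is unseen because some initiator is wasted”. I divided by the whole charge, so my numbers stood lower.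

The flasks gave ochre as the longer, with 80.6 for ochre and 38.4 for violet, a little above my 76.3 and 36.9.

    2 free monomer → self-condensation product (k = 4.60 × 10⁻⁵ M⁻¹ h⁻¹)
    free monomer + living end → monomer in chains + living end, rate k2*[living end]*[free monomer] (k = 24.0 M⁻¹ h⁻¹)
    free monomer + initiator → spent initiator (k = 0.170 M⁻¹ h⁻¹)
    free monomer + initiator → living end + monomer in chains (k = 2.00 M⁻¹ h⁻¹)
    living end + transfer agent → dead chain (kL = 2.20 M⁻¹ h⁻¹)

At the end of violet, the half-life of initiator by the initiating step, 0.38 h, was shorter than that of the living end by transfer, 3.2 h. With 0.56 % of the initiator left and 7.79 % of its charge held as spent initiator, chains begun stood at 91.7 % of the charge, close to the divisor I had used. For the neighbour of violet with 0.44 mol% of initiator, at 2.50 h, 36.9 units per initiator charged gave 16.2 % of monomer in chains, and 36.9 stood as my estimate of the floor under the length. The computed flask gave 15.0 % and 37.1.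

The numbers in the tables stem from a simulated flask on assumed constants; scatter was added.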